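## Retrosynthetic overview

1. The two (Z)-2-methylbut-2-enoates go on last, onto a cis-2,3-diol. The side chain C(=CH2)–CH(OAc)–CH2CH=CMe2 is grown from a CH2CHO arm at C4 (α-methylenation, Brown allylboration, acetylation, cross-metathesis). The oxirane comes from SN2 closure of the tertiary C1–OH onto a C6 mesylate.
2. Key disconnection: bonds C3–C4 and C1–C6 are made in one flask by a [3+3] Michael/aldol annulation. A dihydroxyacetone-type enol silane supplies C1–C2–C3 with all three oxygens; an enal supplies C4–C5–C6.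
3. Enabling feature: C1 and C3 are both oxygenated and both flank oxygenated C2, with the three C–O bonds on one ring face. With C2 as a ketone they are the two α-carbons of a 1,3-dioxan-5-one, whose acetonide ring ties O–C1 and O–C3 cis. C4 (side chain), C5 (CH2) and C6 (C–O) are the β-carbon, α-carbon and carbonyl carbon of an enal.
4. Ring order: 1,3-dioxane (in the starting material) → carbocycle (step 5, as a 2,4-dioxabicyclo[3.3.1]nonan-9-one) → 1,3-dioxolane by acetal migration (step 7) → oxirane (step 8).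
5. Stereocontrol: C4 by the iminium catalyst, relayed to C3, C1 and C6 by the bicyclic frame; C2 by hydroxyl-directed reduction; the side-chain carbinol by reagent-controlled allylboration.

Key step: step 5

Remark: ring positions of the target are numbered as in 7-oxabicyclo[4.1.0]heptane (C1 methyl-bearing oxirane carbon, C2 and C3 the ester carbons, C4 the side-chain carbon, C6 the second oxirane carbon); R/S changes between intermediates of unchanged geometry are CIP effects only, and all simple building blocks and reagents named are taken to be commercial.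

## Route

Step 1
Reactants: 1 2,2-dimethyl-1,3-dioxan-5-one
Product: 2 N,N-dimethylhydrazone of 2,2-dimethyl-1,3-dioxan-5-one
Conditions: Me2NNH2, AcOH (cat.), MgSO4, CH2Cl2, rt
Reagents that add atoms: N,N-dimethylhydrazine, CN(C)N
Why: Hydrazone condensation of the symmetric ketone gives a single product and prepares a clean α-monoalkylation, which the free dioxanone enolate does not allow.

Step 2
Reactants: 2 N,N-dimethylhydrazone of 2,2-dimethyl-1,3-dioxan-5-one
Product: 4 (±)-2,2,4-trimethyl-1,3-dioxan-5-one, via methylated hydrazone 3 (not isolated)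
Conditions: LDA, THF, −78 °C; MeI, −78 °C → rt; then sat. aq. oxalic acid, Et2O, rt
Reagents that add atoms: iodomethane, CI; water, O
Why: Azaenolate alkylation of the symmetric hydrazone followed by two-phase acid hydrolysis should give the monomethyl ketone; the new stereocentre is left racemic on purpose because it is planarised in step 5.

Step 3
Reactants: 4 (±)-2,2,4-trimethyl-1,3-dioxan-5-one
Product: 5 (±)-tert-butyldimethyl[(2,2,4-trimethyl-4H-1,3-dioxin-5-yl)oxy]silane
Conditions: LDA, THF, −78 °C; TBSOTf, −78 → 0 °C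
Reagents that add atoms: tert-butyldimethylsilyl trifluoromethanesulfonate, CC(C)(C)[Si](C)(C)OS(=O)(=O)C(F)(F)F
Why: Kinetic deprotonation at the less hindered OCH2 carbon and O-silylation (kinetic enolate trapping) should give the less substituted silyl enol ether, whose free enol carbon is the future C3.

Step 4
Reactants: 6 3-(tert-butyldimethylsilyloxy)propanal
Product: 7 (E)-5-(tert-butyldimethylsilyloxy)pent-2-enal
Conditions: Ph3P=CHCHO, toluene, 80 °C
Reagents that add atoms: (triphenylphosphoranylidene)acetaldehyde, O=CC=P(c1ccccc1)(c1ccccc1)c1ccccc1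
Why: Wittig olefination with the stabilised formyl ylide should give the E-enal, a simple β-alkyl acceptor without a second conjugated site.

Step 5
Reactants: 5 (±)-tert-butyldimethyl[(2,2,4-trimethyl-4H-1,3-dioxin-5-yl)oxy]silane; 7 (E)-5-(tert-butyldimethylsilyloxy)pent-2-enal
Product: 9 (1S,5R,6R,8R)-6-[2-(tert-butyldimethylsilyloxy)ethyl]-8-hydroxy-1,3,3-trimethyl-2,4-dioxabicyclo[3.3.1]nonan-9-one, via keto aldehyde 8 (not isolated)
Conditions: (2S,5S)-5-benzyl-2-tert-butyl-3-methylimidazolidin-4-one·TFA (20 mol %), CH2Cl2, H2O (2 equiv), −40 °C; then LiCl, DBU, MeCN, 0 °C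
Reagents that add atoms: none
Why: The imidazolidinone and 7 form the E-iminium ion, enol silane 5 adds to its β-carbon (organocatalytic Mukaiyama–Michael addition, 1,4 only), hydrolysis gives keto aldehyde 8, and LiCl/DBU then enolises 8 toward the methyl-bearing α′-carbon, which adds to the aldehyde (intramolecular aldol); the closest known reaction type is the Stork-type α,α′-annulation of a cyclic ketone with an enal to a 2-hydroxybicyclo[3.3.1]nonan-9-one. The carbocycle closes 6-(enolendo)-exo-trig, the only aldol open to 8 because every other enolate would have to form a four-membered ring. C6 of 9 (future C4) is set by the catalyst, the nucleophile entering the β-face anti to the benzyl group, which is the established sense for this catalyst with β-alkyl enals. C5 and C1 of 9 (future C3 and C1) follow from the dioxane ring, which can bridge the new ring only through two axial, hence cis, C–O bonds; since the α-carbon of 8 epimerises under DBU and the racemic methyl-bearing centre of 5 is planarised in the enolate, all isomers of 8 should drain through the chair transition state that keeps the side chain equatorial, that is cis to the neighbouring oxygen. C8 (future C6) is set by the lithium-chelated closed transition state, in which the aldehyde oxygen lies gauche to the ketone and becomes an axial hydroxyl anti to the C1–O bond. The step needs β-face selectivity (catalyst), 1,4-regioselectivity (iminium activation) and a single enolisation mode (ring-size constraint), and once the ring is closed retro-Michael loss of the C6 centre is excluded because the α-carbon has become a bridgehead.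

Step 6
Reactants: 9 (1S,5R,6R,8R)-6-[2-(tert-butyldimethylsilyloxy)ethyl]-8-hydroxy-1,3,3-trimethyl-2,4-dioxabicyclo[3.3.1]nonan-9-one
Product: 10 (1R,5S,6R,8R,9R)-8-[2-(tert-butyldimethylsilyloxy)ethyl]-3,3,5-trimethyl-2,4-dioxabicyclo[3.3.1]nonane-6,9-diol
Conditions: Me4NBH(OAc)3, MeCN/AcOH (1:1), −30 → −20 °C
Reagents that add atoms: none
Why: Evans–Saksena reduction: the axial hydroxyl binds boron and delivers hydride intramolecularly to the carbonyl face it overhangs, which should give the 1,3-anti diol with the new hydroxyl on the side of the two acetal oxygens, while the bridgehead α-carbons cannot epimerise.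

Step 7
Reactants: 10 (1R,5S,6R,8R,9R)-8-[2-(tert-butyldimethylsilyloxy)ethyl]-3,3,5-trimethyl-2,4-dioxabicyclo[3.3.1]nonane-6,9-diol
Product: 11 (3aR,4S,5R,7R,7aR)-7-[2-(tert-butyldimethylsilyloxy)ethyl]-2,2,4-trimethylhexahydro-1,3-benzodioxole-4,5-diol
Conditions: CSA (5 mol %), CH2Cl2, 0 °C → rt
Reagents that add atoms: none
Why: Acid-catalysed acetal migration (intramolecular transketalisation) under thermodynamic control should move the isopropylidene group from the strained bridged 1,3-dioxane, whose inward methyl is pressed against the carbocycle, to the cis-fused 1,3-dioxolane on the two secondary cis-oxygens, which frees the tertiary hydroxyl and changes no stereocentre.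

Step 8
Reactants: 11 (3aR,4S,5R,7R,7aR)-7-[2-(tert-butyldimethylsilyloxy)ethyl]-2,2,4-trimethylhexahydro-1,3-benzodioxole-4,5-diol
Product: 13 (1S,2R,3R,4R,6S)-4-[2-(tert-butyldimethylsilyloxy)ethyl]-2,3-O-isopropylidene-1-methyl-7-oxabicyclo[4.1.0]heptane-2,3-diol, via C5 mesylate 12 (not isolated)
Conditions: MsCl, Et3N, CH2Cl2, 0 °C; then K2CO3, MeOH, rt
Reagents that add atoms: none
Why: Sulfonylation is selective for the secondary over the tertiary hydroxyl, and the tertiary alkoxide then displaces the anti-periplanar mesylate (intramolecular Williamson reaction, SN2 with inversion at the secondary carbon), which places the oxirane on the face of the tertiary oxygen, cis to the dioxolane.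

Step 9
Reactants: 13 (1S,2R,3R,4R,6S)-4-[2-(tert-butyldimethylsilyloxy)ethyl]-2,3-O-isopropylidene-1-methyl-7-oxabicyclo[4.1.0]heptane-2,3-diol
Product: 14 2-[(1S,2R,3R,4R,6S)-2,3-(isopropylidenedioxy)-1-methyl-7-oxabicyclo[4.1.0]heptan-4-yl]ethanol
Conditions: TBAF, THF, 0 °C → rt
Reagents that add atoms: none
Why: Fluoride desilylation of the primary silyl ether should leave oxirane and acetonide untouched.

Step 10
Reactants: 14 2-[(1S,2R,3R,4R,6S)-2,3-(isopropylidenedioxy)-1-methyl-7-oxabicyclo[4.1.0]heptan-4-yl]ethanol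
Product: 15 2-[(1S,2R,3R,4S,6S)-2,3-(isopropylidenedioxy)-1-methyl-7-oxabicyclo[4.1.0]heptan-4-yl]acetaldehyde
Conditions: DMP, NaHCO3, CH2Cl2, rt
Reagents that add atoms: none
Why: Dess–Martin oxidation of the only free hydroxyl should give the aldehyde under buffered, non-epimerising conditions (the ring stereocentre is β to the carbonyl).

Step 11
Reactants: 15 2-[(1S,2R,3R,4S,6S)-2,3-(isopropylidenedioxy)-1-methyl-7-oxabicyclo[4.1.0]heptan-4-yl]acetaldehyde
Product: 16 2-[(1S,2R,3R,4S,6S)-2,3-(isopropylidenedioxy)-1-methyl-7-oxabicyclo[4.1.0]heptan-4-yl]prop-2-enal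
Conditions: 37% aq. CH2O, pyrrolidine (10 mol %), EtCO2H (10 mol %), iPrOH, 45 °C
Reagents that add atoms: formaldehyde, C=O
Why: Amine-catalysed α-methylenation (Mannich condensation and elimination via the enamine) should install the exocyclic methylene of the side chain at the only enolisable position.

Step 12
Reactants: 16 2-[(1S,2R,3R,4S,6S)-2,3-(isopropylidenedioxy)-1-methyl-7-oxabicyclo[4.1.0]heptan-4-yl]prop-2-enal
Product: 17 (3S)-2-[(1S,2R,3R,4S,6S)-2,3-(isopropylidenedioxy)-1-methyl-7-oxabicyclo[4.1.0]heptan-4-yl]hexa-1,5-dien-3-ol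
Conditions: (−)-Ipc2B(allyl), Et2O, −78 °C; then NaOH, H2O2
Reagents that add atoms: (−)-B-allyldiisopinocampheylborane, C=CCB([C@@H]1C[C@@H]2C[C@@H](C2(C)C)[C@H]1C)[C@@H]1C[C@@H]2C[C@@H](C2(C)C)[C@H]1C
Why: Brown allylboration through a chair transition state adds 1,2 to the enal, and the (+)-α-pinene-derived reagent attacks the Si face of the aldehyde, so the (S)-carbinol should form under reagent control.

Step 13
Reactants: 17 (3S)-2-[(1S,2R,3R,4S,6S)-2,3-(isopropylidenedioxy)-1-methyl-7-oxabicyclo[4.1.0]heptan-4-yl]hexa-1,5-dien-3-ol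
Product: 18 (3S)-2-[(1S,2R,3R,4S,6S)-2,3-(isopropylidenedioxy)-1-methyl-7-oxabicyclo[4.1.0]heptan-4-yl]hexa-1,5-dien-3-yl acetate
Conditions: Ac2O, pyridine, DMAP (cat.), CH2Cl2, rt
Reagents that add atoms: acetic anhydride, CC(=O)OC(C)=O
Why: Acylation of the only free hydroxyl proceeds with retention at the carbinol carbon.

Step 14
Reactants: 18 (3S)-2-[(1S,2R,3R,4S,6S)-2,3-(isopropylidenedioxy)-1-methyl-7-oxabicyclo[4.1.0]heptan-4-yl]hexa-1,5-dien-3-yl acetate
Product: 19 (3S)-2-[(1S,2R,3R,4S,6S)-2,3-(isopropylidenedioxy)-1-methyl-7-oxabicyclo[4.1.0]heptan-4-yl]-6-methylhepta-1,5-dien-3-yl acetate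
Conditions: (H2IMes)(PCy3)Cl2Ru=CHPh (5 mol %), 2-methyl-2-butene/CH2Cl2, 40 °C
Reagents that add atoms: 2-methyl-2-butene, CC=C(C)C
Why: Olefin cross-metathesis engages only the monosubstituted alkene, the 1,1-disubstituted alkene being too hindered, and converts vinyl into the prenyl terminus.

Step 15
Reactants: 19 (3S)-2-[(1S,2R,3R,4S,6S)-2,3-(isopropylidenedioxy)-1-methyl-7-oxabicyclo[4.1.0]heptan-4-yl]-6-methylhepta-1,5-dien-3-yl acetate
Product: 20 (3S)-2-[(1R,2R,3R,4S,6S)-2,3-dihydroxy-1-methyl-7-oxabicyclo[4.1.0]heptan-4-yl]-6-methylhepta-1,5-dien-3-yl acetate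
Conditions: AcOH/H2O (4:1), 40 °C
Reagents that add atoms: none
Why: Mild acetal hydrolysis should free the cis-diol, the oxirane being deactivated toward acid opening at its tertiary carbon by the adjacent C2–O bond.

Step 16
Reactants: 20 (3S)-2-[(1R,2R,3R,4S,6S)-2,3-dihydroxy-1-methyl-7-oxabicyclo[4.1.0]heptan-4-yl]-6-methylhepta-1,5-dien-3-yl acetate
Product: 21 (1S,2R,3R,4S,6S)-4-[(3S)-3-acetoxy-6-methylhepta-1,5-dien-2-yl]-1-methyl-7-oxabicyclo[4.1.0]heptane-2,3-diyl bis[(Z)-2-methylbut-2-enoate]
Conditions: angelic acid, 2,4,6-Cl3C6H2COCl, Et3N, toluene, rt; then 20, 80 °C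
Reagents that add atoms: angelic acid, C/C=C(/C)C(=O)O
Why: Yamaguchi-type mixed-anhydride esterification acylates both secondary hydroxyls with retention and, without a nucleophilic acyl-transfer catalyst, should keep the Z geometry of the angelate.

## Compound list

1 | 2,2-dimethyl-1,3-dioxan-5-one | CC1(C)OCC(=O)CO1 | starting material
2 | N,N-dimethylhydrazone of 2,2-dimethyl-1,3-dioxan-5-one | CN(C)N=C1COC(C)(C)OC1 | intermediate
3 | N,N-dimethylhydrazone of (±)-2,2,4-trimethyl-1,3-dioxan-5-one (racemic) | CC1OC(C)(C)OCC1=NN(C)C | intermediate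
4 | (±)-2,2,4-trimethyl-1,3-dioxan-5-one (racemic) | CC1OC(C)(C)OCC1=O | intermediate
5 | (±)-tert-butyldimethyl[(2,2,4-trimethyl-4H-1,3-dioxin-5-yl)oxy]silane (racemic) | CC1OC(C)(C)OC=C1O[Si](C)(C)C(C)(C)C | intermediate
6 | 3-(tert-butyldimethylsilyloxy)propanal | CC(C)(C)[Si](C)(C)OCCC=O | starting material
7 | (E)-5-(tert-butyldimethylsilyloxy)pent-2-enal | CC(C)(C)[Si](C)(C)OCC/C=C/C=O | intermediate
8 | (3R)-5-(tert-butyldimethylsilyloxy)-3-(2,2,6-trimethyl-5-oxo-1,3-dioxan-4-yl)pentanal, epimer mixture at the two dioxanone centres | O=CC[C@@H](CCO[Si](C)(C)C(C)(C)C)C1OC(C)(C)OC(C)C1=O | intermediate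
9 | (1S,5R,6R,8R)-6-[2-(tert-butyldimethylsilyloxy)ethyl]-8-hydroxy-1,3,3-trimethyl-2,4-dioxabicyclo[3.3.1]nonan-9-one (side chain equatorial, hydroxyl axial on the carbocycle) | CC(C)(C)[Si](C)(C)OCC[C@@H]1C[C@@H](O)[C@]2(C)OC(C)(C)O[C@H]1C2=O | intermediate
10 | (1R,5S,6R,8R,9R)-8-[2-(tert-butyldimethylsilyloxy)ethyl]-3,3,5-trimethyl-2,4-dioxabicyclo[3.3.1]nonane-6,9-diol (9-OH syn to the acetal oxygens, 6-OH anti) | CC(C)(C)[Si](C)(C)OCC[C@@H]1C[C@@H](O)[C@]2(C)OC(C)(C)O[C@H]1[C@H]2O | intermediate
11 | (3aR,4S,5R,7R,7aR)-7-[2-(tert-butyldimethylsilyloxy)ethyl]-2,2,4-trimethylhexahydro-1,3-benzodioxole-4,5-diol | CC(C)(C)[Si](C)(C)OCC[C@@H]1C[C@@H](O)[C@](C)(O)[C@@H]2OC(C)(C)O[C@H]12 | intermediate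
12 | C5 methanesulfonate of 11 (tertiary C4 hydroxyl free) | CC(C)(C)[Si](C)(C)OCC[C@@H]1C[C@@H](OS(C)(=O)=O)[C@](C)(O)[C@@H]2OC(C)(C)O[C@H]12 | intermediate
13 | (1S,2R,3R,4R,6S)-4-[2-(tert-butyldimethylsilyloxy)ethyl]-2,3-O-isopropylidene-1-methyl-7-oxabicyclo[4.1.0]heptane-2,3-diol | CC(C)(C)[Si](C)(C)OCC[C@@H]1C[C@@H]2O[C@]2(C)[C@@H]3OC(C)(C)O[C@H]13 | intermediate
14 | 2-[(1S,2R,3R,4R,6S)-2,3-(isopropylidenedioxy)-1-methyl-7-oxabicyclo[4.1.0]heptan-4-yl]ethanol | OCC[C@@H]1C[C@@H]2O[C@]2(C)[C@@H]3OC(C)(C)O[C@H]13 | intermediate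
15 | 2-[(1S,2R,3R,4S,6S)-2,3-(isopropylidenedioxy)-1-methyl-7-oxabicyclo[4.1.0]heptan-4-yl]acetaldehyde | O=CC[C@@H]1C[C@@H]2O[C@]2(C)[C@@H]3OC(C)(C)O[C@H]13 | intermediate
16 | 2-[(1S,2R,3R,4S,6S)-2,3-(isopropylidenedioxy)-1-methyl-7-oxabicyclo[4.1.0]heptan-4-yl]prop-2-enal | C=C(C=O)[C@@H]1C[C@@H]2O[C@]2(C)[C@@H]3OC(C)(C)O[C@H]13 | intermediate
17 | (3S)-2-[(1S,2R,3R,4S,6S)-2,3-(isopropylidenedioxy)-1-methyl-7-oxabicyclo[4.1.0]heptan-4-yl]hexa-1,5-dien-3-ol | C=C([C@H](CC=C)O)[C@@H]1C[C@@H]2O[C@]2(C)[C@@H]3OC(C)(C)O[C@H]13 | intermediate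
18 | (3S)-2-[(1S,2R,3R,4S,6S)-2,3-(isopropylidenedioxy)-1-methyl-7-oxabicyclo[4.1.0]heptan-4-yl]hexa-1,5-dien-3-yl acetate | C=C([C@H](CC=C)OC(C)=O)[C@@H]1C[C@@H]2O[C@]2(C)[C@@H]3OC(C)(C)O[C@H]13 | intermediate
19 | (3S)-2-[(1S,2R,3R,4S,6S)-2,3-(isopropylidenedioxy)-1-methyl-7-oxabicyclo[4.1.0]heptan-4-yl]-6-methylhepta-1,5-dien-3-yl acetate | C=C([C@H](CC=C(C)C)OC(C)=O)[C@@H]1C[C@@H]2O[C@]2(C)[C@@H]3OC(C)(C)O[C@H]13 | intermediate
20 | (3S)-2-[(1R,2R,3R,4S,6S)-2,3-dihydroxy-1-methyl-7-oxabicyclo[4.1.0]heptan-4-yl]-6-methylhepta-1,5-dien-3-yl acetate | C=C([C@H](CC=C(C)C)OC(C)=O)[C@@H]1C[C@@H]2O[C@]2(C)[C@H](O)[C@@H]1O | intermediate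
21 | (1S,2R,3R,4S,6S)-4-[(3S)-3-acetoxy-6-methylhepta-1,5-dien-2-yl]-1-methyl-7-oxabicyclo[4.1.0]heptane-2,3-diyl bis[(Z)-2-methylbut-2-enoate] | C=C([C@H](CC=C(C)C)OC(C)=O)[C@@H]1C[C@@H]2O[C@]2(C)[C@H](OC(=O)/C(C)=C\C)[C@@H]1OC(=O)/C(C)=C\C | target

## Step count and risks

Total step count: 16. Longest linear sequence: 15 (steps 1–3 and 5–16; step 4 is the one-step side branch).

**Step 5.** The aldol closure may run through an open, non-chelated arrangement or equilibrate by retro-aldol, so that the C8 hydroxyl of the bicycle ends up equatorial (syn to the C1–O bond). That epimer would misdirect the reduction in step 6 and cannot be displaced in step 8.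

**Step 7.** The acetal may migrate onto the tertiary oxygen instead of the secondary one, or stop at a mixture of the two cis-fused dioxolanes, because the thermodynamic difference between them is small. The fallback sets out from 10 and comes back at 11. It replaces equilibration by kinetic differentiation of secondary and tertiary hydroxyls. The bridged acetal is first cleaved completely (PPTS, MeOH, 0 °C; the strained acetonide should go before the silyl ether) to the tetraol, (1R,2S,3R,4R,5R)-5-[2-(tert-butyldimethylsilyloxy)ethyl]-2-methylcyclohexane-1,2,3,4-tetrol F1. F1 is then treated with 2-methoxypropene and catalytic PPTS at −20 °C. The enol ether adds to a secondary hydroxyl, and the mixed ketal can close only onto the neighbouring cis secondary hydroxyl, which gives 11.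

**Step 15.** Acid-promoted opening of the trisubstituted oxirane (hydrolysis or attack by a freed neighbouring hydroxyl) may compete with hydrolysis of the dioxolane. The fallback sets out from 19 and comes back at 21. It takes the oxirane out of the way as a halohydrin and closes it again in the last operation. Li2NiBr4 in THF should open the oxirane at the secondary carbon, remote from the C2 oxygen, with inversion, giving the trans-bromohydrin acetonide F2. Aqueous acetic acid then removes the acetonide with no oxirane present, giving the bromo triol F3. Mixed-anhydride angeloylation as in step 16 esterifies the two secondary hydroxyls, giving the bromohydrin bis-angelate F4. K2CO3 in acetone closes the tertiary alkoxide onto the bromide, with a second inversion, to give 21.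

Further compounds
F1 | step 7 | (1R,2S,3R,4R,5R)-5-[2-(tert-butyldimethylsilyloxy)ethyl]-2-methylcyclohexane-1,2,3,4-tetrol | CC(C)(C)[Si](C)(C)OCC[C@@H]1C[C@@H](O)[C@](C)(O)[C@H](O)[C@@H]1O
F2 | step 15 | trans-bromohydrin of 19 (bromide at the former C6, tertiary hydroxyl at C1, acetonide retained) | C=C([C@H](CC=C(C)C)OC(C)=O)[C@@H]1C[C@@H](Br)[C@](C)(O)[C@@H]2OC(C)(C)O[C@H]12
F3 | step 15 | bromo triol from F2 (acetonide removed) | C=C([C@H](CC=C(C)C)OC(C)=O)[C@@H]1C[C@@H](Br)[C@](C)(O)[C@H](O)[C@@H]1O
F4 | step 15 | bromohydrin bis[(Z)-2-methylbut-2-enoate] from F3 | C=C([C@H](CC=C(C)C)OC(C)=O)[C@@H]1C[C@@H](Br)[C@](C)(O)[C@H](OC(=O)/C(C)=C\C)[C@@H]1OC(=O)/C(C)=C\C
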